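Numbering used below: butenolide O1, C2 (C=O), C3, C4, C5; chroman O1, C2 to C8a.

**Retrosynthetic overview**
1. Feature: the quaternary butenolide carbon C5 carries O1, the CH2-chromanyl arm, the exocyclic CO2Me carbon and ring carbon C4. C4 and the ester carbon can both come from ester carbons, so C5 is the central carbon of an O-acylated 2-benzyltartronate (an acyloxymalonate).
2. Last disconnections: three benzyl ethers (hydrogenolysis), then the C4-aryl bond (Suzuki-Miyaura coupling of the C4 triflate of a tetronic acid).
3. Key disconnection, C3-C4: a group-selective Dieckmann closure. The methoxyacetate enolate takes one of the two CO2Me groups under control of a chiral lithium amide aggregate, which closes the butenolide and sets C5.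
4. The precursor needs one C-C bond (C5-CH2): dimethyl 2-(methoxyacetoxy)malonate is alkylated with the (R)-3-benzyloxychroman-6-ylmethyl bromide. Its carbinol centre comes from Jacobsen-Katsuki epoxidation of a bought chromene followed by benzylic hydrogenolysis.
5. Ring order: the benzopyran is bought intact, a transient oxirane is made in step 1 and opened in step 2, and the butenolide is closed in step 9.

Key step: step 9

Assumption: the sense of induction of the chiral aggregate in step 9 cannot be predicted. The route is written for the tetramine antipode leading to (5R); a first run shows which one that is.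

**Step 1**
Reactants: 1 2,2-dimethyl-2H-chromene-6-carbonitrile
Product: 2 (3R,4R)-3,4-epoxy-2,2-dimethylchromane-6-carbonitrile
Conditions: (R,R)-[N,N'-bis(3,5-di-tert-butylsalicylidene)cyclohexane-1,2-diaminato]MnCl (4 mol %), 4-phenylpyridine N-oxide (cat.), aq NaOCl (Na2HPO4 buffer, pH 11.3), CH2Cl2, 0 °C
Reagents that add atoms: sodium hypochlorite, [Na+].[O-]Cl
Why: Jacobsen-Katsuki epoxidation, for which cis-configured aryl-conjugated 2,2-dimethylchromenes are the ideal substrate class; the (R,R) complex should deliver oxygen to the face that gives the (3R,4R)-epoxide, which sets the later carbinol centre C3, and recrystallisation should allow an upgrade of optical purity.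

**Step 2**
Reactants: 2 (3R,4R)-3,4-epoxy-2,2-dimethylchromane-6-carbonitrile
Product: 3 (R)-3-hydroxy-2,2-dimethylchromane-6-carbonitrile
Conditions: H2 (1 atm, stopped after one equivalent), 10% Pd/C, EtOAc, rt
Reagents that add atoms: none
Why: Catalytic hydrogenolysis of a benzylic epoxide cleaves only the benzylic C4-O bond, so C3 keeps its configuration and its R descriptor (CIP order O > C2 > C4 > H is unchanged), and an aryl nitrile is reduced much more slowly over Pd/C at 1 atm in a neutral aprotic solvent.

**Step 3**
Reactants: 3 (R)-3-hydroxy-2,2-dimethylchromane-6-carbonitrile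
Product: 5 (R)-3-(benzyloxy)-2,2-dimethylchromane-6-carbonitrile, via sodium alkoxide 4 (not isolated)
Conditions: NaH, THF/DMF, 0 °C; then BnBr, n-Bu4NI (cat.), 0 °C to rt
Reagents that add atoms: benzyl bromide, BrCc1ccccc1
Why: Williamson ether synthesis on the preformed alkoxide leaves the C3-O bond intact (configuration retained), tolerates the nitrile and the aryl ether, and installs a group that falls in the last step together with the catechol benzyl ethers.

**Step 4**
Reactants: 5 (R)-3-(benzyloxy)-2,2-dimethylchromane-6-carbonitrile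
Product: 7 (R)-3-(benzyloxy)-2,2-dimethylchromane-6-carbaldehyde, via N-diisobutylaluminio aldimine 6 (not isolated)
Conditions: i-Bu2AlH (1.2 equiv), toluene, -78 to 0 °C; then 1 M HCl
Reagents that add atoms: water, O
Why: Partial hydride reduction of a nitrile stops at the N-aluminated imine 6, which is hydrolysed to the aldehyde on acidic work-up, while the benzyl ether and the chroman are inert.

**Step 5**
Reactants: 7 (R)-3-(benzyloxy)-2,2-dimethylchromane-6-carbaldehyde
Product: 8 [(R)-3-(benzyloxy)-2,2-dimethylchroman-6-yl]methanol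
Conditions: NaBH4, MeOH, 0 °C
Reagents that add atoms: none
Why: Borohydride reduction of an aromatic aldehyde is chemoselective and creates no stereocentre.

**Step 6**
Reactants: 8 [(R)-3-(benzyloxy)-2,2-dimethylchroman-6-yl]methanol
Product: 9 (R)-3-(benzyloxy)-6-(bromomethyl)-2,2-dimethylchromane
Conditions: PBr3 (0.4 equiv), Et2O, 0 °C; cold aqueous wash, used crude
Reagents that add atoms: phosphorus tribromide, BrP(Br)Br
Why: Bromination of a benzylic alcohol through its phosphite ester (SN2 by bromide) is fast at 0 °C and spares the benzyl ether; the p-alkoxybenzyl bromide ionises easily and is therefore taken on without chromatography.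

**Step 7**
Reactants: 10 methoxyacetic acid; 11 dimethyl 2-bromomalonate
Product: 13 dimethyl 2-(2-methoxyacetoxy)malonate, via triethylammonium methoxyacetate 12 (not isolated)
Conditions: 10 (2.0 equiv), Et3N (1.0 equiv), MeCN, 0 °C; then 11 (1.0 equiv), rt
Reagents that add atoms: none
Why: SN2 displacement of a doubly activated bromide by a carboxylate, with the excess acid buffering the medium so that neither 11 nor the acidic C-H of 13 is deprotonated.

**Step 8**
Reactants: 13 dimethyl 2-(2-methoxyacetoxy)malonate; 9 (R)-3-(benzyloxy)-6-(bromomethyl)-2,2-dimethylchromane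
Product: 15 dimethyl 2-{[(R)-3-(benzyloxy)-2,2-dimethylchroman-6-yl]methyl}-2-(2-methoxyacetoxy)malonate, via sodium malonate enolate 14 (not isolated)
Conditions: 13 (1.1 equiv), NaH (1.0 equiv), THF/DMF 4:1, 0 °C; then 9, 0 °C to rt
Reagents that add atoms: none
Why: Malonic ester alkylation of the stabilised carbanion 14 with a very reactive benzylic bromide (SN2); the single equivalent of NaH is consumed by the far more acidic malonate C-H, so no base able to enolise the methoxyacetate remains and 15 cannot cyclise early and unselectively.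

**Step 9**
Reactants: 15 dimethyl 2-{[(R)-3-(benzyloxy)-2,2-dimethylchroman-6-yl]methyl}-2-(2-methoxyacetoxy)malonate
Product: 18 methyl (5R)-5-{[(3R)-3-(benzyloxy)-2,2-dimethylchroman-6-yl]methyl}-4-hydroxy-3-methoxy-2-oxo-2,5-dihydrofuran-5-carboxylate, via lithium enolate 16 (not isolated), via lithium tetronate 17 (not isolated)
Conditions: C2-symmetric N,N'-bis[1-phenyl-2-(piperidin-1-yl)ethyl]propane-1,3-diamine (1.2 equiv, using the enantiomer that gives 5R), n-BuLi (2.4 equiv), THF, 0 °C; then -78 °C, slow addition of 15 (final 0.02 M), -78 to -40 °C; cold 1 M HCl (tetramine recovered from the aqueous layer)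
Reagents that add atoms: none
Why: Proposed new method: the chiral dilithium diamide removes a proton from the methoxyacetate CH2, the only enolisable position of 15, and enolate 16, whose geometry is fixed by Li chelation between the enolate oxygen and the alpha-OMe group, should stay bound to the remaining N-Li unit in a mixed aggregate; its carbon (future C3) then adds to one malonate ester carbonyl (future C4), methoxide leaves and the second basic site removes C3-H to give tetronate 17. The closest known reaction types are the Dieckmann closure of alpha-acyloxy esters to tetronic acids with achiral bases and the addition of lithium ester enolates to carbonyl compounds steered by chiral lithium amides as non-covalent auxiliaries, whereas a group-selective version on a malonate has not been described. The butenolide ring (O1-C2-C3-C4-C5) closes in the 5-(enolexo)-exo-trig mode. The new stereocentre C5 is defined only by which CO2Me group is attacked, and the controlling element is the chiral aggregate, which should tell the lithium-binding spectator ester from the non-coordinating CH2Ar arm on the two faces of the forming ring. Because 15 already holds the (3R)-chroman centre the two esters are diastereotopic rather than enantiotopic, but that centre lies six bonds from C5 and gives no useful bias, so the selectivity needed is reagent-controlled group selectivity, while site selectivity is secured by the substrate (one acidic CH2, no proton at C5, five-membered closure favoured over intermolecular Claisen reaction at high dilution). Formation of the stabilised tetronate anion makes the closure irreversible, so C5 cannot be scrambled by a retro-Dieckmann path.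

**Step 10**
Reactants: 18 methyl (5R)-5-{[(3R)-3-(benzyloxy)-2,2-dimethylchroman-6-yl]methyl}-4-hydroxy-3-methoxy-2-oxo-2,5-dihydrofuran-5-carboxylate
Product: 19 methyl (5R)-5-{[(3R)-3-(benzyloxy)-2,2-dimethylchroman-6-yl]methyl}-3-methoxy-2-oxo-4-(trifluoromethylsulfonyloxy)-2,5-dihydrofuran-5-carboxylate
Conditions: Tf2O (1.2 equiv), i-Pr2NEt (1.5 equiv), CH2Cl2, -78 °C
Reagents that add atoms: trifluoromethanesulfonic anhydride, O=S(=O)(OS(=O)(=O)C(F)(F)F)C(F)(F)F
Why: O-sulfonylation of a tetronic acid takes place at the vinylogous-acid oxygen on C4 and gives the vinyl triflate, while C5 carries no acidic hydrogen and is unaffected.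

**Step 11**
Reactants: 19 the C4 triflate; 20 3,4-bis(benzyloxy)phenylboronic acid
Product: 21 methyl (5R)-4-[3,4-bis(benzyloxy)phenyl]-5-{[(3R)-3-(benzyloxy)-2,2-dimethylchroman-6-yl]methyl}-3-methoxy-2-oxo-2,5-dihydrofuran-5-carboxylate
Conditions: Pd(OAc)2 (5 mol %), SPhos (2-dicyclohexylphosphino-2',6'-dimethoxybiphenyl, 10 mol %), K3PO4 (2 equiv), toluene/H2O 20:1, 60 °C
Reagents that add atoms: none
Why: Suzuki-Miyaura coupling: 4-triflyloxybutenolides are electron-poor vinyl triflates that add readily to zerovalent palladium, the bulky electron-rich biarylphosphine should help at a carbon flanked by OMe and quaternary C5, and C5 is not involved.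

**Step 12**
Reactants: 21 the tris(benzyl) ether
Product: 22 methyl (5R)-4-(3,4-dihydroxyphenyl)-5-{[(3R)-3-hydroxy-2,2-dimethylchroman-6-yl]methyl}-3-methoxy-2-oxo-2,5-dihydrofuran-5-carboxylate (target)
Conditions: H2 (1 atm), 10% Pd/C, EtOAc/MeOH 1:1, rt
Reagents that add atoms: none
Why: Catalytic hydrogenolysis removes the two aryl benzyl ethers and the secondary alkyl benzyl ether in one operation, while the tetrasubstituted push-pull butenolide C=C, the methyl ester and both stereocentres should stay untouched at 1 atm.

**Compound list**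
1 | 2,2-dimethyl-2H-chromene-6-carbonitrile | CC1(C)C=Cc2cc(C#N)ccc2O1 | starting material
2 | (3R,4R)-3,4-epoxy-2,2-dimethylchromane-6-carbonitrile | N#Cc1ccc2c(c1)[C@H]3O[C@H]3C(C)(C)O2 | intermediate
3 | (R)-3-hydroxy-2,2-dimethylchromane-6-carbonitrile | N#Cc1ccc2c(c1)C[C@@H](O)C(C)(C)O2 | intermediate
4 | sodium alkoxide of 3 (not isolated) | [Na+].N#Cc1ccc2c(c1)C[C@@H]([O-])C(C)(C)O2 | intermediate
5 | (R)-3-(benzyloxy)-2,2-dimethylchromane-6-carbonitrile | N#Cc1ccc2c(c1)C[C@@H](OCc3ccccc3)C(C)(C)O2 | intermediate
6 | N-diisobutylaluminio aldimine of 7 (not isolated) | CC(C)C[Al](CC(C)C)N=Cc1ccc2c(c1)C[C@@H](OCc3ccccc3)C(C)(C)O2 | intermediate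
7 | (R)-3-(benzyloxy)-2,2-dimethylchromane-6-carbaldehyde | O=Cc1ccc2c(c1)C[C@@H](OCc3ccccc3)C(C)(C)O2 | intermediate
8 | [(R)-3-(benzyloxy)-2,2-dimethylchroman-6-yl]methanol | OCc1ccc2c(c1)C[C@@H](OCc3ccccc3)C(C)(C)O2 | intermediate
9 | (R)-3-(benzyloxy)-6-(bromomethyl)-2,2-dimethylchromane | BrCc1ccc2c(c1)C[C@@H](OCc3ccccc3)C(C)(C)O2 | intermediate
10 | methoxyacetic acid | COCC(=O)O | starting material
11 | dimethyl 2-bromomalonate | COC(=O)C(Br)C(=O)OC | starting material
12 | triethylammonium methoxyacetate (not isolated) | CC[NH+](CC)CC.COCC(=O)[O-] | intermediate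
13 | dimethyl 2-(2-methoxyacetoxy)malonate | COCC(=O)OC(C(=O)OC)C(=O)OC | intermediate
14 | sodium enolate of 13 (not isolated) | [Na+].COCC(=O)OC(C(=O)OC)=C([O-])OC | intermediate
15 | dimethyl 2-{[(R)-3-(benzyloxy)-2,2-dimethylchroman-6-yl]methyl}-2-(2-methoxyacetoxy)malonate | COCC(=O)OC(Cc1ccc2c(c1)C[C@@H](OCc3ccccc3)C(C)(C)O2)(C(=O)OC)C(=O)OC | intermediate
16 | OMe-chelated lithium enolate of 15, OMe and OLi cis (not isolated) | [Li+].CO/C=C(\[O-])OC(Cc1ccc2c(c1)C[C@@H](OCc3ccccc3)C(C)(C)O2)(C(=O)OC)C(=O)OC | intermediate
17 | lithium tetronate of 18 (not isolated) | [Li+].COC(=O)[C@]1(Cc2ccc3c(c2)C[C@@H](OCc4ccccc4)C(C)(C)O3)OC(=O)C(OC)=C1[O-] | intermediate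
18 | methyl (5R)-5-{[(3R)-3-(benzyloxy)-2,2-dimethylchroman-6-yl]methyl}-4-hydroxy-3-methoxy-2-oxo-2,5-dihydrofuran-5-carboxylate | COC(=O)[C@]1(Cc2ccc3c(c2)C[C@@H](OCc4ccccc4)C(C)(C)O3)OC(=O)C(OC)=C1O | intermediate
19 | C4 triflate of 18, (5R,3'R) | COC(=O)[C@]1(Cc2ccc3c(c2)C[C@@H](OCc4ccccc4)C(C)(C)O3)OC(=O)C(OC)=C1OS(=O)(=O)C(F)(F)F | intermediate
20 | 3,4-bis(benzyloxy)phenylboronic acid | OB(O)c1ccc(OCc2ccccc2)c(OCc2ccccc2)c1 | starting material
21 | methyl (5R)-4-[3,4-bis(benzyloxy)phenyl]-5-{[(3R)-3-(benzyloxy)-2,2-dimethylchroman-6-yl]methyl}-3-methoxy-2-oxo-2,5-dihydrofuran-5-carboxylate | COC(=O)[C@]1(Cc2ccc3c(c2)C[C@@H](OCc4ccccc4)C(C)(C)O3)OC(=O)C(OC)=C1c1ccc(OCc2ccccc2)c(OCc2ccccc2)c1 | intermediate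
22 | methyl (5R)-4-(3,4-dihydroxyphenyl)-5-{[(3R)-3-hydroxy-2,2-dimethylchroman-6-yl]methyl}-3-methoxy-2-oxo-2,5-dihydrofuran-5-carboxylate | COC(=O)[C@]1(Cc2ccc3c(c2)C[C@@H](O)C(C)(C)O3)OC(=O)C(OC)=C1c1ccc(O)c(O)c1 | target

Total step count: 12. Longest linear sequence: 11 steps (steps 1 to 6 and 8 to 12, from 1 to 22).

**Steps most likely to fail**

1. **Step 9.** The aggregate may discriminate too weakly between the two ester groups. The methoxyacetyl group may also be lost, either by ketene extrusion from the enolate or by attack of liberated methoxide on substrate that is not yet enolised.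
   Fallback (known chemistry), from 15 back to 18: the closure is run as an ordinary Dieckmann tetronic acid synthesis with LiN(SiMe3)2 (2.2 equiv) in THF at -78 °C. This should give 18 together with its C5 epimer, methyl (5S)-5-{[(3R)-3-(benzyloxy)-2,2-dimethylchroman-6-yl]methyl}-4-hydroxy-3-methoxy-2-oxo-2,5-dihydrofuran-5-carboxylate F1. Because of the enantiopure chroman centre the two are diastereomers, so preparative HPLC or fractional crystallisation should separate them. Selection is thus replaced by resolution, at the cost of half the material.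

2. **Step 11.** Oxidative addition and transmetalation may be slow at a carbon flanked by OMe and the quaternary C5. Base may hydrolyse the vinylogous acyl triflate back to the tetronate, and the electron-rich boronic acid may protodeboronate.
   Fallback, from 19 back to 21: a base-free and palladium-free conjugate addition-elimination. 4-Bromo-1,2-bis(benzyloxy)benzene F2 is treated with t-BuLi (2 equiv, THF, -78 °C) to give 3,4-bis(benzyloxy)phenyllithium F3. CuBr·SMe2 (0.5 equiv) converts this into lithium bis[3,4-bis(benzyloxy)phenyl]cuprate F4. Adding 19 at -78 °C should replace the triflate by the aryl group, as is known for beta-triflyloxy enoates, without touching the esters.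

3. **Step 8.** The labile p-alkoxybenzyl bromide may decay before it is captured, the hindered tertiary carbanion may attack slowly, and acyl transfer may occur between enolate 14 and ester groups.
   Fallback, from 9 back to 15: the C5-O acyl bond is made after the C-C bond. The sodium salt of dimethyl malonate F5 (excess, NaH, THF) is alkylated with 9 to give dimethyl 2-{[(R)-3-(benzyloxy)-2,2-dimethylchroman-6-yl]methyl}malonate F6. Davis oxidation of its sodium enolate with 2-(phenylsulfonyl)-3-phenyloxaziridine gives dimethyl 2-{[(R)-3-(benzyloxy)-2,2-dimethylchroman-6-yl]methyl}-2-hydroxymalonate F7. Acylation with methoxyacetyl chloride F8 (pyridine, DMAP, CH2Cl2) then gives 15.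

**Further compounds**
F1 | step 9 | methyl (5S)-5-{[(3R)-3-(benzyloxy)-2,2-dimethylchroman-6-yl]methyl}-4-hydroxy-3-methoxy-2-oxo-2,5-dihydrofuran-5-carboxylate | COC(=O)[C@@]1(Cc2ccc3c(c2)C[C@@H](OCc4ccccc4)C(C)(C)O3)OC(=O)C(OC)=C1O
F2 | step 11 | 4-bromo-1,2-bis(benzyloxy)benzene (bought) | Brc1ccc(OCc2ccccc2)c(OCc2ccccc2)c1
F3 | step 11 | 3,4-bis(benzyloxy)phenyllithium | [Li]c1ccc(OCc2ccccc2)c(OCc2ccccc2)c1
F4 | step 11 | lithium bis[3,4-bis(benzyloxy)phenyl]cuprate | [Li+].[Cu-](c1ccc(OCc2ccccc2)c(OCc2ccccc2)c1)c1ccc(OCc2ccccc2)c(OCc2ccccc2)c1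
F5 | step 8 | dimethyl malonate (bought) | COC(=O)CC(=O)OC
F6 | step 8 | dimethyl 2-{[(R)-3-(benzyloxy)-2,2-dimethylchroman-6-yl]methyl}malonate | COC(=O)C(Cc1ccc2c(c1)C[C@@H](OCc3ccccc3)C(C)(C)O2)C(=O)OC
F7 | step 8 | dimethyl 2-{[(R)-3-(benzyloxy)-2,2-dimethylchroman-6-yl]methyl}-2-hydroxymalonate | COC(=O)C(O)(Cc1ccc2c(c1)C[C@@H](OCc3ccccc3)C(C)(C)O2)C(=O)OC
F8 | step 8 | methoxyacetyl chloride (bought) | COCC(=O)Cl
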